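**Retrosynthetic overview**
- The six-membered ring is closed last: the C5–C6 bond comes from a reductive aldol cyclisation of a cyclopentane carrying an enone arm and a β,γ-unsaturated ketone arm (sets C5 and C6), followed by desilylation.
- The C6 ketone arm comes from a 1,3-dithiane alkylated with an (E)-allylic bromide that carries the arene. The E-alkene comes from Zr-catalysed carboalumination and Pd benzyl coupling.
- The C4 enone arm comes from a vinyllithium addition to a neopentyl aldehyde, then oxidation.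
- Both arms grow from one cis-fused δ-lactone, made by the proposed catalytic enantioselective Baeyer–Villiger desymmetrisation of meso cis-1,5-dimethylbicyclo[3.3.0]octan-3-one (fixes both quaternary carbons).
- Ring order: the cyclopentane is present in the commercial diketone, the δ-lactone is a temporary ring, and the cyclohexanone is formed in the aldol step.

Assumption: compounds 1, 9, 14 and 18 are bought, and for each chiral ligand (steps 3 and 19) the antipode used is the one that a screening run shows to give the drawn configuration.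

Abbreviations: Ar = 2-(tert-butyldimethylsilyloxy)-5-methoxy-3-methylphenyl; TBS = tert-butyldimethylsilyl; TES = triethylsilyl. Target positions follow indan-4-one numbering (C3a, C4 ketone, C5, C6 carbinol, C7, C7a).

**Core lactone and dithiane**

Step 1
Reactants: 1 cis-1,5-dimethylbicyclo[3.3.0]octane-3,7-dione (meso)
Product: 2 monoketal of 1 (meso)
Conditions: 2,2-dimethylpropane-1,3-diol (1.0 equiv), TsOH·H2O (cat.), PhH, reflux, Dean–Stark
Reagents that add atoms: 2,2-dimethylpropane-1,3-diol, OCC(C)(C)CO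
Why: Acid-catalysed ketalisation protects one of two equivalent ketones statistically (dione and bisketal are recycled) and touches no stereocentre.

Step 2
Reactants: 2 monoketal of 1
Product: 5 cis-1,5-dimethylbicyclo[3.3.0]octan-3-one (meso), via monoketal hydrazone 3 (not isolated), via deoxygenated ketal 4 (not isolated)
Conditions: N2H4·H2O, KOH, diethylene glycol, 130 → 200 °C; then 2 M HCl, THF, rt
Reagents that add atoms: water, O
Why: Wolff–Kishner reduction (Huang–Minlon procedure) removes the free ketone and aqueous acid then hydrolyses the ketal, the quaternary ring-fusion carbons being unable to epimerise.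

Step 3
Reactants: 5 cis-1,5-dimethylbicyclo[3.3.0]octan-3-one (meso)
Product: 6 (4aR,7aR)-4a,7a-dimethylhexahydrocyclopenta[c]pyran-3(1H)-one
Conditions: Sc(OTf)3 (5 mol %), C2-symmetric N,N′-dioxide ligand (6 mol %, one antipode; two pipecolic acid 2,4,6-triisopropylanilide units joined at the ring nitrogens by a propane-1,3-diyl linker, both nitrogens as N-oxides), mCPBA (1.3 equiv), EtOAc, −20 °C
Reagents that add atoms: mCPBA, OOC(=O)c1cccc(Cl)c1
Why: Proposed new method: a catalytic enantioselective Baeyer–Villiger desymmetrisation of a meso cyclopentanone, in which the Sc(OTf)3/N,N′-dioxide complex binds ketone and peracid so that the Criegee adduct forms inside the chiral pocket, and because migration needs the migrating C–C bond antiperiplanar to the O–O bond the bulky anilide arms let only one of the two enantiotopic CH2–C(=O) bonds reach that alignment, so oxygen is inserted on one side only and the absolute configuration of both quaternary carbons (4aR,7aR) is fixed, the slow uncatalysed peracid oxidation of cyclopentanones at −20 °C leaving room for catalyst control; the closest known reaction type is the chiral Lewis acid (or chiral phosphoric acid) catalysed asymmetric Baeyer–Villiger oxidation of prochiral cyclobutanones and cyclohexanones, which has not been shown for meso cyclopentanones.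

Step 4
Reactants: 6 (4aR,7aR)-lactone
Product: 7 (4aR,7aR)-4a,7a-dimethyloctahydrocyclopenta[c]pyran-3-ol (lactol, both anomers)
Conditions: i-Bu2AlH (1.1 equiv), CH2Cl2, −78 °C; aq. potassium sodium tartrate
Reagents that add atoms: none
Why: Partial reduction of a lactone stops at the lactol because the tetrahedral aluminate is stable at −78 °C, and the new anomeric centre is lost in step 5.

Step 5
Reactants: 7 lactol
Product: 8 [(1R,2R)-2-(1,3-dithian-2-ylmethyl)-1,2-dimethylcyclopentyl]methanol
Conditions: HS(CH2)3SH, BF3·OEt2, CH2Cl2, −20 → 0 °C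
Reagents that add atoms: propane-1,3-dithiol, SCCCS
Why: Lewis acid-mediated dithioacetalisation traps the open hydroxy-aldehyde form of the lactol, masking C6 as an acyl anion equivalent and freeing the neopentyl alcohol that becomes C4.

**Arene side chain**

Step 6
Reactants: 9 4-methoxy-2-methylphenol
Product: 10 2-hydroxy-5-methoxy-3-methylbenzaldehyde
Conditions: (CH2O)n, MgCl2, Et3N, MeCN, reflux; aq. HCl
Reagents that add atoms: formaldehyde (from paraformaldehyde), C=O
Why: Magnesium phenoxide-directed ortho-formylation (Casnati–Skattebøl reaction) goes to the only free position ortho to the hydroxyl group.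

Step 7
Reactants: 10 2-hydroxy-5-methoxy-3-methylbenzaldehyde
Product: 11 2-(tert-butyldimethylsilyloxy)-5-methoxy-3-methylbenzaldehyde
Conditions: TBSCl, imidazole, DMF, rt
Reagents that add atoms: tert-butyldimethylsilyl chloride, CC(C)(C)[Si](C)(C)Cl
Why: Silylation gives a phenol protecting group that survives organolithiums and is removed at the end by fluoride without acid, which would cyclise the ortho-allyl phenol to a chroman.

Step 8
Reactants: 11 silyl-protected aldehyde
Product: 12 [2-(tert-butyldimethylsilyloxy)-5-methoxy-3-methylphenyl]methanol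
Conditions: NaBH4, MeOH/THF, −10 °C; quench at pH 6
Reagents that add atoms: none
Why: Borohydride reduction of the aldehyde at low temperature with a mildly acidic quench avoids aryl-to-benzyl silyl migration.

Step 9
Reactants: 12 benzyl alcohol
Product: 13 tert-butyl[2-(chloromethyl)-4-methoxy-6-methylphenoxy]dimethylsilane
Conditions: PPh3, N-chlorosuccinimide, THF, 0 °C → rt
Reagents that add atoms: N-chlorosuccinimide, ClN1C(=O)CCC1=O
Why: Appel-type chlorination converts the benzylic alcohol into the chloride under neutral conditions that leave the aryl silyl ether intact.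

Step 10
Reactants: 13 benzyl chloride; 14 prop-2-yn-1-ol
Product: 16 (2E)-4-Ar-2-methylbut-2-en-1-ol, via alkenylalane 15 (not isolated)
Conditions: 14, AlMe3 (3 equiv), Cp2ZrCl2 (0.25 equiv), ClCH2CH2Cl, 0 °C → rt; then 13, Pd(PPh3)4 (5 mol %), THF, rt; aq. HCl work-up
Reagents that add atoms: trimethylaluminium, C[Al](C)C
Why: Negishi zirconium-catalysed carboalumination adds methyl and aluminium syn across the alkyne (methyl to the internal carbon), and cross-coupling of the alkenylalane with the benzyl chloride under zerovalent palladium catalysis proceeds with retention, which sets the E trisubstituted alkene.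

Step 11
Reactants: 16 allylic alcohol
Product: 17 tert-butyl{2-[(2E)-4-bromo-3-methylbut-2-en-1-yl]-4-methoxy-6-methylphenoxy}dimethylsilane
Conditions: CBr4, PPh3, 2,6-lutidine, CH2Cl2, −20 → 0 °C
Reagents that add atoms: carbon tetrabromide, BrC(Br)(Br)Br
Why: Appel bromination of the primary allylic alcohol is an SN2 displacement that keeps the alkene position and E geometry.

**Enone arm building block**

Step 12
Reactants: 18 2-methylbut-3-yn-2-ol
Product: 19 triethyl[(2-methylbut-3-yn-2-yl)oxy]silane
Conditions: Et3SiCl, imidazole, DMAP (cat.), DMF, rt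
Reagents that add atoms: triethylsilyl chloride, CC[Si](Cl)(CC)CC
Why: Silylation protects the tertiary alcohol as an ether that tolerates the organometallic steps and leaves with fluoride at the end.

Step 13
Reactants: 19 silyl-protected alkynol
Product: 21 triethyl{[(3E)-4-iodo-2-methylbut-3-en-2-yl]oxy}silane, via alkenylzirconocene 20 (not isolated)
Conditions: Cp2Zr(H)Cl, THF, rt; then I2, 0 °C
Reagents that add atoms: iodine, II
Why: Hydrozirconation adds Zr–H syn with zirconium on the terminal carbon and iodinolysis retains geometry, giving the E vinyl iodide.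

**Assembly**

Step 14
Reactants: 8 hydroxy dithiane; 17 allylic bromide
Product: 23 [(1R,2R)-2-({2-[(2E)-4-Ar-2-methylbut-2-en-1-yl]-1,3-dithian-2-yl}methyl)-1,2-dimethylcyclopentyl]methanol, via dilithio dianion 22 (not isolated)
Conditions: 8, n-BuLi (2.1 equiv), THF, −30 °C; then 17, DMPU, −78 → −30 °C
Reagents that add atoms: none
Why: Corey–Seebach dithiane alkylation through the O,C-dilithio species forms the C6–CH2 bond by SN2 attack at the primary allylic carbon, so the E alkene is kept and the later ketone is β,γ-unsaturated without an allyl-transposition problem.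

Step 15
Reactants: 23 dithiane alcohol
Product: 24 (1R,2R)-2-({2-[(2E)-4-Ar-2-methylbut-2-en-1-yl]-1,3-dithian-2-yl}methyl)-1,2-dimethylcyclopentane-1-carbaldehyde
Conditions: SO3·pyridine, DMSO, i-Pr2NEt, CH2Cl2, 0 °C
Reagents that add atoms: none
Why: Parikh–Doering oxidation converts the neopentyl alcohol into a non-enolisable aldehyde without oxidising the dithiane sulfur.

Step 16
Reactants: 24 aldehyde; 21 vinyl iodide
Product: 26 (2E)-1-[(1R,2R)-2-({2-[(2E)-4-Ar-2-methylbut-2-en-1-yl]-1,3-dithian-2-yl}methyl)-1,2-dimethylcyclopentyl]-4-methyl-4-(triethylsilyloxy)pent-2-en-1-ol (both carbinol epimers), via vinyllithium 25 (not isolated)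
Conditions: 21, t-BuLi (2 equiv per iodide), Et2O, −78 °C; then 24, THF, −78 → −40 °C
Reagents that add atoms: none
Why: Iodine–lithium exchange with retention gives the E vinyllithium, which undergoes 1,2-addition to the aldehyde, and the new carbinol centre is irrelevant because step 17 oxidises it.

Step 17
Reactants: 26 allylic alcohol
Product: 27 (2E)-1-[(1R,2R)-2-({2-[(2E)-4-Ar-2-methylbut-2-en-1-yl]-1,3-dithian-2-yl}methyl)-1,2-dimethylcyclopentyl]-4-methyl-4-(triethylsilyloxy)pent-2-en-1-one
Conditions: SO3·pyridine, DMSO, i-Pr2NEt, CH2Cl2, 0 °C → rt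
Reagents that add atoms: none
Why: Parikh–Doering oxidation of the allylic alcohol gives the enone that will deliver the C5 enolate regiospecifically.

Step 18
Reactants: 27 enone dithiane
Product: 28 (4E)-6-Ar-1-[(1R,2R)-1,2-dimethyl-2-[(2E)-4-methyl-4-(triethylsilyloxy)pent-2-enoyl]cyclopentyl]-4-methylhex-4-en-2-one
Conditions: MeI, CaCO3, MeCN/H2O (9:1), 40 °C
Reagents that add atoms: water, O
Why: Alkylative dithiane hydrolysis under buffered neutral conditions unmasks the C6 ketone without moving its β,γ double bond into conjugation.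

Step 19
Reactants: 28 keto enone
Product: 29 (3aR,5R,6R,7aR)-6-[(2E)-4-Ar-2-methylbut-2-en-1-yl]-6-hydroxy-3a,7a-dimethyl-5-[2-methyl-2-(triethylsilyloxy)propyl]octahydro-4H-inden-4-one
Conditions: [(Ph3P)CuH]6 (0.2 equiv), DTBM-SEGPHOS (1.2 equiv, one antipode), PhMe, −40 → −10 °C; aq. NH4Cl
Reagents that add atoms: none
Why: Reductive aldol cyclisation, in which conjugate hydride delivery from the ligated copper hydride gives the Z copper enolate at C5 only (no base, so the β,γ-unsaturated ketone neither enolises nor isomerises) and this enolate closes the six-membered ring onto the C6 ketone through a chair with the C6 side chain and the C5 substituent equatorial and the new oxygen axial, the enantiopure bisphosphine choosing between the two near-mirror-image chair closures so that C5 and C6 are both set R.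

Step 20
Reactants: 29 bis-silyl aldol
Product: 30 (3aR,5R,6R,7aR)-6-hydroxy-6-[(2E)-4-(2-hydroxy-5-methoxy-3-methylphenyl)-2-methylbut-2-en-1-yl]-5-(2-hydroxy-2-methylpropyl)-3a,7a-dimethyloctahydro-4H-inden-4-one
Conditions: Bu4NF, AcOH (1:1), THF, 0 °C → rt
Reagents that add atoms: none
Why: Buffered fluoride desilylation removes the aryl TBS and tertiary TES ethers without acid (no chroman formation or dehydration) and without free base (no retro-aldol or C5 epimerisation).

**Compound list**

1 | cis-1,5-dimethylbicyclo[3.3.0]octane-3,7-dione (meso; methyls on both ring-fusion carbons) | O=C1C[C@@]2(C)CC(=O)C[C@@]2(C)C1 | starting material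
2 | monoketal of 1 with 2,2-dimethylpropane-1,3-diol (meso) | O=C1C[C@@]2(C)CC3(OCC(C)(C)CO3)C[C@@]2(C)C1 | intermediate
3 | hydrazone of the free ketone of 2 | NN=C1C[C@@]2(C)CC3(OCC(C)(C)CO3)C[C@@]2(C)C1 | intermediate
4 | 2,2-dimethylpropane-1,3-diyl ketal of 5 (meso) | C1C[C@@]2(C)CC3(OCC(C)(C)CO3)C[C@@]2(C)C1 | intermediate
5 | cis-1,5-dimethylbicyclo[3.3.0]octan-3-one (meso) | O=C1C[C@@]2(C)CCC[C@@]2(C)C1 | intermediate
6 | (4aR,7aR)-4a,7a-dimethylhexahydrocyclopenta[c]pyran-3(1H)-one (cis-fused δ-lactone) | O=C1C[C@@]2(C)CCC[C@@]2(C)CO1 | intermediate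
7 | (4aR,7aR)-4a,7a-dimethyloctahydrocyclopenta[c]pyran-3-ol (lactol, both anomers) | OC1C[C@@]2(C)CCC[C@@]2(C)CO1 | intermediate
8 | [(1R,2R)-2-(1,3-dithian-2-ylmethyl)-1,2-dimethylcyclopentyl]methanol | S1CCCSC1C[C@@]2(C)CCC[C@@]2(C)CO | intermediate
9 | 4-methoxy-2-methylphenol | COc1ccc(O)c(C)c1 | starting material
10 | 2-hydroxy-5-methoxy-3-methylbenzaldehyde | COc1cc(C)c(O)c(C=O)c1 | intermediate
11 | 2-(tert-butyldimethylsilyloxy)-5-methoxy-3-methylbenzaldehyde | COc1cc(C)c(O[Si](C)(C)C(C)(C)C)c(C=O)c1 | intermediate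
12 | [2-(tert-butyldimethylsilyloxy)-5-methoxy-3-methylphenyl]methanol | COc1cc(C)c(O[Si](C)(C)C(C)(C)C)c(CO)c1 | intermediate
13 | tert-butyl[2-(chloromethyl)-4-methoxy-6-methylphenoxy]dimethylsilane | COc1cc(C)c(O[Si](C)(C)C(C)(C)C)c(CCl)c1 | intermediate
14 | prop-2-yn-1-ol | C#CCO | starting material
15 | (E)-alkenylalane, dimethylaluminium on the alkene CH cis to methyl, alcohol as its dimethylaluminium alkoxide | C[Al](C)/C=C(\C)CO[Al](C)C | intermediate
16 | (2E)-4-[2-(tert-butyldimethylsilyloxy)-5-methoxy-3-methylphenyl]-2-methylbut-2-en-1-ol | COc1cc(C)c(O[Si](C)(C)C(C)(C)C)c(C/C=C(\C)CO)c1 | intermediate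
17 | tert-butyl{2-[(2E)-4-bromo-3-methylbut-2-en-1-yl]-4-methoxy-6-methylphenoxy}dimethylsilane | COc1cc(C)c(O[Si](C)(C)C(C)(C)C)c(C/C=C(\C)CBr)c1 | intermediate
18 | 2-methylbut-3-yn-2-ol | C#CC(C)(C)O | starting material
19 | triethyl[(2-methylbut-3-yn-2-yl)oxy]silane | C#CC(C)(C)O[Si](CC)(CC)CC | intermediate
20 | (E)-alkenyl(chloro)zirconocene from 19 | Cl[Zr](/C=C/C(C)(C)O[Si](CC)(CC)CC)(C1C=CC=C1)C1C=CC=C1 | intermediate
21 | triethyl{[(3E)-4-iodo-2-methylbut-3-en-2-yl]oxy}silane | I/C=C/C(C)(C)O[Si](CC)(CC)CC | intermediate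
22 | O,C-dilithio derivative of 8 (lithium alkoxide, 2-lithio-1,3-dithiane) | [Li]C1(SCCCS1)C[C@@]2(C)CCC[C@@]2(C)CO[Li] | intermediate
23 | [(1R,2R)-2-({2-[(2E)-4-Ar-2-methylbut-2-en-1-yl]-1,3-dithian-2-yl}methyl)-1,2-dimethylcyclopentyl]methanol | COc1cc(C)c(O[Si](C)(C)C(C)(C)C)c(C/C=C(\C)CC2(SCCCS2)C[C@@]3(C)CCC[C@@]3(C)CO)c1 | intermediate
24 | (1R,2R)-2-({2-[(2E)-4-Ar-2-methylbut-2-en-1-yl]-1,3-dithian-2-yl}methyl)-1,2-dimethylcyclopentane-1-carbaldehyde | COc1cc(C)c(O[Si](C)(C)C(C)(C)C)c(C/C=C(\C)CC2(SCCCS2)C[C@@]3(C)CCC[C@@]3(C)C=O)c1 | intermediate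
25 | (E)-vinyllithium from 21 | [Li]/C=C/C(C)(C)O[Si](CC)(CC)CC | intermediate
26 | (2E)-allylic alcohol from 24 and 25 (both carbinol epimers) | COc1cc(C)c(O[Si](C)(C)C(C)(C)C)c(C/C=C(\C)CC2(SCCCS2)C[C@@]3(C)CCC[C@@]3(C)C(O)/C=C/C(C)(C)O[Si](CC)(CC)CC)c1 | intermediate
27 | (2E)-enone with the C6 carbon still a 1,3-dithiane | COc1cc(C)c(O[Si](C)(C)C(C)(C)C)c(C/C=C(\C)CC2(SCCCS2)C[C@@]3(C)CCC[C@@]3(C)C(=O)/C=C/C(C)(C)O[Si](CC)(CC)CC)c1 | intermediate
28 | (4E)-6-Ar-1-[(1R,2R)-1,2-dimethyl-2-[(2E)-4-methyl-4-(triethylsilyloxy)pent-2-enoyl]cyclopentyl]-4-methylhex-4-en-2-one | COc1cc(C)c(O[Si](C)(C)C(C)(C)C)c(C/C=C(\C)CC(=O)C[C@@]2(C)CCC[C@@]2(C)C(=O)/C=C/C(C)(C)O[Si](CC)(CC)CC)c1 | intermediate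
29 | (3aR,5R,6R,7aR)-6-[(2E)-4-Ar-2-methylbut-2-en-1-yl]-6-hydroxy-3a,7a-dimethyl-5-[2-methyl-2-(triethylsilyloxy)propyl]octahydro-4H-inden-4-one | COc1cc(C)c(O[Si](C)(C)C(C)(C)C)c(C/C=C(\C)C[C@@]2(O)C[C@@]3(C)CCC[C@@]3(C)C(=O)[C@@H]2CC(C)(C)O[Si](CC)(CC)CC)c1 | intermediate
30 | (3aR,5R,6R,7aR)-6-hydroxy-6-[(2E)-4-(2-hydroxy-5-methoxy-3-methylphenyl)-2-methylbut-2-en-1-yl]-5-(2-hydroxy-2-methylpropyl)-3a,7a-dimethyloctahydro-4H-inden-4-one (CNP0190381.3) | COc1cc(C)c(O)c(C/C=C(\C)C[C@@]2(O)C[C@@]3(C)CCC[C@@]3(C)C(=O)[C@@H]2CC(C)(C)O)c1 | target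

**Totals and risks**

Total step count: 20. Longest linear sequence: 13 steps (9 → 30 through steps 6–11 and 14–20). The core branch 1 → 30 is 12 steps.

The three steps most likely to fail:

For step 3 (the proposed new reaction), the cyclopentanone may react too slowly under the chiral Lewis acid, or the enantioselectivity may be low. The fallback uses known chemistry, sets out from 5 and comes back at 6. Enantioselective deprotonation of 5 with lithium (R,R)- or (S,S)-bis(1-phenylethyl)amide (LiCl, THF, −100 °C, Me3SiCl present) gives the scalemic silyl enol ether (1S,5R)-1,5-dimethyl-3-(trimethylsilyloxy)bicyclo[3.3.0]oct-2-ene F1. Ozonolysis (O3, CH2Cl2/MeOH, −78 °C) with NaBH4 work-up gives 2-[(1R,2R)-2-(hydroxymethyl)-1,2-dimethylcyclopentyl]acetic acid F2. TsOH in toluene then closes F2 to lactone 6.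

For step 14, the alkoxide-bearing, β-quaternary dithiane may lithiate incompletely, and O-alkylation or allylic transposition may compete. The fallback drops the dithiane altogether, sets out from lactone 6 and bromide 17, and comes back at 28. PhSO2Na in DMF converts 17 into the allylic phenyl sulfone F3. Its α-lithio derivative F4 (n-BuLi, THF, −78 °C, 2.1 equiv) opens lactone 6 to the β-keto sulfone F5. SmI2 in THF/MeOH at −78 °C removes the sulfonyl group to give the hydroxy β,γ-unsaturated ketone F6, and Dess–Martin oxidation gives the keto aldehyde F7. Aldehyde-selective coupling with vinyl iodide 21 (CrCl2, NiCl2 cat., DMSO) gives the allylic alcohol F8, and a second Dess–Martin oxidation gives 28.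

For step 19, hydride delivery to the hindered enone β-carbon may be slow, the copper enolate may be protonated without cyclising, or the wrong C5/C6 facial pair may form, because the substrate itself gives little bias. The fallback separates enolate formation from ring closure, sets out from 28 and comes back at 29. RhCl(PPh3)3-catalysed 1,4-hydrosilylation with Et3SiH (PhH, 50 °C) gives the Z triethylsilyl enol ether F9 regiospecifically. BF3·OEt2 (CH2Cl2, −78 °C) then effects an intramolecular Mukaiyama aldol addition onto the C6 ketone and gives 29 after aqueous work-up. The Lewis acid can be varied to tune the diastereomer ratio.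

**Further compounds**

F1 | step 3 | (1S,5R)-1,5-dimethyl-3-(trimethylsilyloxy)bicyclo[3.3.0]oct-2-ene | C[Si](C)(C)OC=1C[C@@]2(C)CCC[C@@]2(C)C=1
F2 | step 3 | 2-[(1R,2R)-2-(hydroxymethyl)-1,2-dimethylcyclopentyl]acetic acid | OC(=O)C[C@@]1(C)CCC[C@@]1(C)CO
F3 | step 14 | tert-butyl{4-methoxy-2-methyl-6-[(2E)-3-methyl-4-(phenylsulfonyl)but-2-en-1-yl]phenoxy}dimethylsilane | COc1cc(C)c(O[Si](C)(C)C(C)(C)C)c(C/C=C(\C)CS(=O)(=O)c2ccccc2)c1
F4 | step 14 | α-lithio derivative of F3 | COc1cc(C)c(O[Si](C)(C)C(C)(C)C)c(C/C=C(\C)C([Li])S(=O)(=O)c2ccccc2)c1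
F5 | step 14 | (4E)-6-Ar-1-[(1R,2R)-2-(hydroxymethyl)-1,2-dimethylcyclopentyl]-4-methyl-3-(phenylsulfonyl)hex-4-en-2-one (both C3 epimers) | COc1cc(C)c(O[Si](C)(C)C(C)(C)C)c(C/C=C(\C)C(C(=O)C[C@@]2(C)CCC[C@@]2(C)CO)S(=O)(=O)c3ccccc3)c1
F6 | step 14 | (4E)-6-Ar-1-[(1R,2R)-2-(hydroxymethyl)-1,2-dimethylcyclopentyl]-4-methylhex-4-en-2-one | COc1cc(C)c(O[Si](C)(C)C(C)(C)C)c(C/C=C(\C)CC(=O)C[C@@]2(C)CCC[C@@]2(C)CO)c1
F7 | step 14 | (1R,2R)-2-[(4E)-6-Ar-4-methyl-2-oxohex-4-en-1-yl]-1,2-dimethylcyclopentane-1-carbaldehyde | COc1cc(C)c(O[Si](C)(C)C(C)(C)C)c(C/C=C(\C)CC(=O)C[C@@]2(C)CCC[C@@]2(C)C=O)c1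
F8 | step 14 | (4E)-6-Ar-1-[(1R,2R)-2-[(2E)-1-hydroxy-4-methyl-4-(triethylsilyloxy)pent-2-en-1-yl]-1,2-dimethylcyclopentyl]-4-methylhex-4-en-2-one (both carbinol epimers) | COc1cc(C)c(O[Si](C)(C)C(C)(C)C)c(C/C=C(\C)CC(=O)C[C@@]2(C)CCC[C@@]2(C)C(O)/C=C/C(C)(C)O[Si](CC)(CC)CC)c1
F9 | step 19 | (4E)-6-Ar-1-[(1R,2R)-1,2-dimethyl-2-[(1Z)-4-methyl-1,4-bis(triethylsilyloxy)pent-1-en-1-yl]cyclopentyl]-4-methylhex-4-en-2-one | COc1cc(C)c(O[Si](C)(C)C(C)(C)C)c(C/C=C(\C)CC(=O)C[C@@]2(C)CCC[C@@]2(C)/C(O[Si](CC)(CC)CC)=C/CC(C)(C)O[Si](CC)(CC)CC)c1
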